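**Plan**
- Retrosynthetic cuts, in order: C13=C14 of the butenolide (from a C13 sulfoxide); C8–C9 of ring B (radical closure of an 8,9-seco-labdane that carries a C9 ketone and a C8=C17 vinyl group); C12–C13 (Michael addition to a C9 vinyl ketone); C9–C11 (vinyl Grignard on a C10 aldehyde); the two C4 methyls (enolate alkylation); C1–C10 and C4–C5 (Diels–Alder, ring A).
- Forward order: ring A first by Diels–Alder reaction of an (E)-enal, then the C11–C16 chain on the C9 carbonyl, then ring B last by the C8–C9 closure, then the butenolide double bond.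
- Enabling feature: in ring B (C5–C6–C7–C8–C9–C10) the tertiary carbinol C9 is flanked by C8H(C17H3). The unit C17H3–C8H–C9(OH) is the adduct of H•, a C8=C17 vinyl group and a C9 ketone, and C5/C10, already trans on ring A, allow only the trans-decalin.
- Stereochemistry: C10 and C5 from the Diels–Alder step (absolute from a chiral salen–chromium Lewis acid, relative from the (E)-geometry of the enal); C3 from a thermodynamic dissolving-metal reduction; C8 and C9 from the chair transition state of the key closure.

Key step: step 10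

Remark: positions are given in labdane numbering (ring A = C1–C5, C10; ring B = C5–C10; C17 = methyl on C8; C11–C16 = side chain and lactone).
Assumption: the facial sense of the salen–chromium catalyst with this α,β-disubstituted enal is taken by analogy with α-substituted acroleins; the catalyst enantiomer that gives the (1R,6S) adduct 5 is used and is written here as (R,R).

**Step 1**
Reactants: 1 pent-4-enal; 2 2-(triphenylphosphoranylidene)propanal
Product: 3 (2E)-2-methylhepta-2,6-dienal
Conditions: toluene, 80 °C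
Reagents that add atoms: none
Why: Wittig olefination with the stabilised ylide should be (E)-selective, placing the formyl group trans to the butenyl chain, which later becomes the trans C5/C10 relationship.

**Step 2**
Reactants: 3 (2E)-2-methylhepta-2,6-dienal; 4 (1E)-3-[(tert-butyldimethylsilyl)oxy]-N,N-dimethylbuta-1,3-dien-1-amine
Product: 5 (1R,6S)-6-(but-3-en-1-yl)-4-[(tert-butyldimethylsilyl)oxy]-2-(dimethylamino)-1-methylcyclohex-3-ene-1-carbaldehyde (epimers at the amino carbon, used crude)
Conditions: (R,R)-[Cr(salen)]SbF6 (5 mol%, from [Cr(salen)]Cl and AgSbF6; salen = N,N′-bis(3,5-di-tert-butylsalicylidene)cyclohexane-1,2-diamine dianion), 4 Å molecular sieves, CH2Cl2, −40 → −20 °C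
Reagents that add atoms: none
Why: Lewis-acid-catalysed Diels–Alder reaction in which the CH2 terminus of the amino siloxy diene bonds to the β-carbon (C5) and the aminated terminus to the α-carbon (C10) of the enal; suprafacial addition keeps formyl and butenyl trans, and the chiral trivalent chromium complex shields one face of the bound enal to set the absolute configuration of both centres.

**Step 3**
Reactants: 5 cycloadduct aldehyde
Product: 7 (4R,5S)-5-(but-3-en-1-yl)-4-(1-hydroxyprop-2-en-1-yl)-4-methylcyclohex-2-en-1-one (carbinol epimers), via amino silyl enol ether carbinol 6 (not isolated)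
Conditions: CH2=CHMgBr (1.5 equiv), THF, −78 °C; then 1 M HCl, THF, 0 °C
Reagents that add atoms: vinylmagnesium bromide, C=C[Mg]Br
Why: Grignard addition to the neopentyl aldehyde, then acid hydrolysis of the silyl enol ether and E1cB loss of dimethylamine, should give the enone; the carbinol epimers do not matter because this centre is oxidised in step 6.

**Step 4**
Reactants: 7 enone carbinol
Product: 9 (4S,5R)-5-(but-3-en-1-yl)-4-(1-hydroxyprop-2-en-1-yl)-4,6,6-trimethylcyclohex-2-en-1-one, via monomethyl enone 8 (not isolated)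
Conditions: LiN(iPr)2 (2.2 equiv), THF, −78 °C; MeI (1.1 equiv), −78 → −30 °C; then LiN(iPr)2 (1.2 equiv), −78 °C; MeI (1.5 equiv), −78 → 0 °C
Reagents that add atoms: iodomethane, CI
Why: enolate alkylation of the cross-conjugated dienolate; the enone has no γ-hydrogen (C10 is quaternary), so C4 is the only acidic CH2 and is methylated twice, while the lithium alkoxide should not be methylated by MeI in THF at low temperature.

**Step 5**
Reactants: 9 gem-dimethyl enone
Product: 11 (1S,3S,4S)-3-(but-3-en-1-yl)-4-(1-hydroxyprop-2-en-1-yl)-2,2,4-trimethylcyclohexan-1-ol, via saturated ketone 10 (not isolated)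
Conditions: Li (10 equiv), NH3(l)/THF, −78 °C; then MeOH (excess), −78 → −33 °C; NH4Cl
Reagents that add atoms: none
Why: dissolving-metal (Birch-type) reduction saturates the enone via its enolate and, once MeOH releases the ketone, reduces it to the thermodynamically preferred equatorial C3 alcohol (cis to the equatorial butenyl group, 3β); isolated alkenes and the allylic alkoxide are inert.

**Step 6**
Reactants: 11 diol
Product: 12 1-[(1S,2S,4S)-2-(but-3-en-1-yl)-4-hydroxy-1,3,3-trimethylcyclohexyl]prop-2-en-1-one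
Conditions: activated MnO2 (20 equiv), CH2Cl2, rt
Reagents that add atoms: none
Why: chemoselective allylic oxidation; MnO2 should oxidise the vinyl carbinol at C9 and leave the saturated C3 hydroxyl untouched.

**Step 7**
Reactants: 13 3-bromooxolan-2-one (α-bromo-γ-butyrolactone, racemic); 14 benzenethiol
Product: 15 3-(phenylsulfanyl)oxolan-2-one (racemic)
Conditions: K2CO3, acetone, 0 °C → rt
Reagents that add atoms: none
Why: SN2 displacement of the activated α-bromide by thiolate.

**Step 8**
Reactants: 12 vinyl ketone; 15 3-(phenylsulfanyl)oxolan-2-one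
Product: 16 3-{3-[(1S,2S,4S)-2-(but-3-en-1-yl)-4-hydroxy-1,3,3-trimethylcyclohexyl]-3-oxopropyl}-3-(phenylsulfanyl)oxolan-2-one (C13 epimers)
Conditions: 15 (1.3 equiv), KOtBu (10 mol%), THF, −20 → 0 °C
Reagents that add atoms: none
Why: base-catalysed Michael addition of the sulfur- and lactone-stabilised enolate to the unhindered C12 of the vinyl ketone (1,2-addition is blocked by the neopentyl carbonyl); the C13 epimers converge when C13 becomes sp2 in step 11.

**Step 9**
Reactants: 16 hydroxy keto lactone
Product: 17 (1S,3S,4S)-3-(but-3-en-1-yl)-2,2,4-trimethyl-4-{3-[2-oxo-3-(phenylsulfanyl)oxolan-3-yl]propanoyl}cyclohexyl acetate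
Conditions: Ac2O, pyridine, DMAP (cat.), CH2Cl2, rt
Reagents that add atoms: acetic anhydride, CC(=O)OC(C)=O
Why: DMAP-catalysed acylation of the only hydroxyl group in the molecule.

**Step 10**
Reactants: 17 seco-labdane ketone–alkene
Product: 18 (3S,5S,8R,9R,10S)-3-acetoxy-9-hydroxy-13-(phenylsulfanyl)labdan-16,15-olide (3β-OAc, 9α-OH, 8α-methyl; C13 epimers)
Conditions: Fe(acac)3 (0.5 equiv), PhSiH3 (2.5 equiv), degassed EtOH (0.02 M), 60 °C
Reagents that add atoms: none
Why: An iron hydride formed from Fe(acac)3, PhSiH3 and EtOH transfers a hydrogen atom to the terminal carbon C17 of the vinyl group, giving the secondary C8 radical with the C17 methyl in place; this radical adds to the C9 ketone carbon, and the tertiary alkoxy radical is reduced by divalent iron and protonated by EtOH. The closest known reaction type is the iron-mediated, hydrogen-atom-transfer-initiated radical cyclisation of alkene-tethered α-quaternary ketones to tertiary cycloalkanols. Ring B closes in a 6-exo-trig mode onto the C=O carbon, and only the trans ring fusion is possible because C5 and C10 already carry their chains trans on ring A. C8 is set by the chair transition state, where the methyl must be equatorial (8α) to avoid a 1,3-diaxial clash with the axial C10 methyl; C9 is set by the larger CH2CH2R arm taking the equatorial site and the small oxygen the axial one (9α-OH), helped by the reversibility of radical addition to C=O, which lets the more stable alkoxy radical accumulate before reduction. The step needs hydrogen-atom transfer to the single electron-rich alkene and closure before the radical is quenched; the substrate secures this because it holds no other alkene or radical acceptor (the butenolide double bond is still masked as the sulfide, and ester carbonyls do not accept alkyl radicals) and the ketone lies five atoms from the radical.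

**Step 11**
Reactants: 18 cyclised sulfide
Product: 20 (3S,5S,8R,9R,10S)-3-acetoxy-9-hydroxylabd-13-en-16,15-olide (target), via sulfoxide 19 (not isolated)
Conditions: mCPBA (1.05 equiv), CH2Cl2, −78 °C; then toluene, pyridine (2 equiv), 110 °C
Reagents that add atoms: none
Why: sulfide oxidation and thermal syn-elimination of the sulfoxide, which in α-alkyl-α-sulfinyl-γ-butyrolactones should go into the ring towards C14–H to give the conjugated endocyclic butenolide; acetate and the hindered tertiary C9 hydroxyl are not affected.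

**Compound list**
1 | pent-4-enal | C=CCCC=O | starting material
2 | 2-(triphenylphosphoranylidene)propanal | CC(C=O)=P(c1ccccc1)(c1ccccc1)c1ccccc1 | starting material
3 | (2E)-2-methylhepta-2,6-dienal | C=CCC/C=C(\C)C=O | intermediate
4 | (1E)-3-[(tert-butyldimethylsilyl)oxy]-N,N-dimethylbuta-1,3-dien-1-amine | CN(C)/C=C/C(=C)O[Si](C)(C)C(C)(C)C | starting material
5 | (1R,6S)-6-(but-3-en-1-yl)-4-[(tert-butyldimethylsilyl)oxy]-2-(dimethylamino)-1-methylcyclohex-3-ene-1-carbaldehyde | C1(O[Si](C)(C)C(C)(C)C)=CC(N(C)C)[C@@](C=O)(C)[C@@H](CCC=C)C1 | intermediate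
6 | 1-[(1R,6S)-6-(but-3-en-1-yl)-4-[(tert-butyldimethylsilyl)oxy]-2-(dimethylamino)-1-methylcyclohex-3-en-1-yl]prop-2-en-1-ol | C1(O[Si](C)(C)C(C)(C)C)=CC(N(C)C)[C@@](C(O)C=C)(C)[C@@H](CCC=C)C1 | intermediate
7 | (4R,5S)-5-(but-3-en-1-yl)-4-(1-hydroxyprop-2-en-1-yl)-4-methylcyclohex-2-en-1-one | O=C1C=C[C@@](C(O)C=C)(C)[C@@H](CCC=C)C1 | intermediate
8 | (4S,5S)-5-(but-3-en-1-yl)-4-(1-hydroxyprop-2-en-1-yl)-4,6-dimethylcyclohex-2-en-1-one | O=C1C=C[C@@](C(O)C=C)(C)[C@@H](CCC=C)C1C | intermediate
9 | (4S,5R)-5-(but-3-en-1-yl)-4-(1-hydroxyprop-2-en-1-yl)-4,6,6-trimethylcyclohex-2-en-1-one | O=C1C=C[C@@](C(O)C=C)(C)[C@@H](CCC=C)C1(C)C | intermediate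
10 | (3R,4S)-3-(but-3-en-1-yl)-4-(1-hydroxyprop-2-en-1-yl)-2,2,4-trimethylcyclohexan-1-one | O=C1CC[C@@](C(O)C=C)(C)[C@@H](CCC=C)C1(C)C | intermediate
11 | (1S,3S,4S)-3-(but-3-en-1-yl)-4-(1-hydroxyprop-2-en-1-yl)-2,2,4-trimethylcyclohexan-1-ol | O[C@H]1CC[C@@](C(O)C=C)(C)[C@@H](CCC=C)C1(C)C | intermediate
12 | 1-[(1S,2S,4S)-2-(but-3-en-1-yl)-4-hydroxy-1,3,3-trimethylcyclohexyl]prop-2-en-1-one | O[C@H]1CC[C@@](C(=O)C=C)(C)[C@@H](CCC=C)C1(C)C | intermediate
13 | 3-bromooxolan-2-one | O=C1OCCC1Br | starting material
14 | benzenethiol | Sc1ccccc1 | starting material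
15 | 3-(phenylsulfanyl)oxolan-2-one | O=C1OCCC1Sc1ccccc1 | intermediate
16 | 3-{3-[(1S,2S,4S)-2-(but-3-en-1-yl)-4-hydroxy-1,3,3-trimethylcyclohexyl]-3-oxopropyl}-3-(phenylsulfanyl)oxolan-2-one | O[C@H]1CC[C@@](C(=O)CCC2(Sc3ccccc3)CCOC2=O)(C)[C@@H](CCC=C)C1(C)C | intermediate
17 | (1S,3S,4S)-3-(but-3-en-1-yl)-2,2,4-trimethyl-4-{3-[2-oxo-3-(phenylsulfanyl)oxolan-3-yl]propanoyl}cyclohexyl acetate | CC(=O)O[C@H]1CC[C@@](C(=O)CCC2(Sc3ccccc3)CCOC2=O)(C)[C@@H](CCC=C)C1(C)C | intermediate
18 | (3S,5S,8R,9R,10S)-3-acetoxy-9-hydroxy-13-(phenylsulfanyl)labdan-16,15-olide | CC(=O)O[C@H]1CC[C@@]2(C)[C@@H](CC[C@@H](C)[C@]2(O)CCC2(Sc3ccccc3)CCOC2=O)C1(C)C | intermediate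
19 | (3S,5S,8R,9R,10S)-3-acetoxy-9-hydroxy-13-(phenylsulfinyl)labdan-16,15-olide | CC(=O)O[C@H]1CC[C@@]2(C)[C@@H](CC[C@@H](C)[C@]2(O)CCC2(S(=O)c3ccccc3)CCOC2=O)C1(C)C | intermediate
20 | (3S,5S,8R,9R,10S)-3-acetoxy-9-hydroxylabd-13-en-16,15-olide | CC(=O)O[C@H]1CC[C@@]2(C)[C@@H](CC[C@@H](C)[C@]2(O)CCC2=CCOC2=O)C1(C)C | target

**Step count**
Total steps: 11. Longest linear sequence: 10 (steps 1–6 and 8–11; step 7 is a one-step side branch).

**Steps most likely to fail**

Step 10 (key closure). The C8 radical may be quenched by hydrogen-atom donation before it closes on the hindered C9 ketone (net hydrogenation of the vinyl group), and reversible opening of the alkoxy radical may erode conversion and facial control at C9. Fallback, from 17 back to 18: Markovnikov hydroiodination of the vinyl group (NaI, Me3SiCl, H2O, MeCN, 0 °C) gives the secondary iodide (1S,3S,4S)-3-(3-iodobutyl)-2,2,4-trimethyl-4-{3-[2-oxo-3-(phenylsulfanyl)oxolan-3-yl]propanoyl}cyclohexyl acetate F5 as a mixture of C8 epimers, both of which give the same planar radical. Et3B with air (toluene, rt) then generates the C8 radical by iodine-atom abstraction in an atom-transfer chain that contains no hydride donor. After the same 6-exo addition to the ketone, the alkoxy radical is trapped irreversibly at boron, which releases the ethyl radical that carries the chain. Aqueous work-up hydrolyses the borinate to 18, where the route resumes.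

Step 2 (asymmetric Diels–Alder). The uncatalysed background cycloaddition of the very reactive diene may compete with the catalysed path for this α,β-disubstituted enal, so that facial selectivity is poor. Fallback, from 3 back to 7, uses auxiliary control in place of catalyst control. (2S,5S)-2,5-Diphenylpyrrolidine is condensed with 4-methoxybut-3-en-2-one to the vinylogous amide (3E)-4-[(2S,5S)-2,5-diphenylpyrrolidin-1-yl]but-3-en-2-one F1. KN(SiMe3)2 and tBuMe2SiCl (THF, −78 °C) convert it into the C2-symmetric diene (2S,5S)-1-{(1E)-3-[(tert-butyldimethylsilyl)oxy]buta-1,3-dien-1-yl}-2,5-diphenylpyrrolidine F2. Thermal Diels–Alder reaction of F2 with 3 (toluene, 20–60 °C) should give (1R,6S)-6-(but-3-en-1-yl)-4-[(tert-butyldimethylsilyl)oxy]-2-[(2S,5S)-2,5-diphenylpyrrolidin-1-yl]-1-methylcyclohex-3-ene-1-carbaldehyde F3 under control of the auxiliary, whose enantiomer is chosen by the same analogy as for the catalyst. CH2=CHMgBr then gives the carbinol 1-[(1R,6S)-6-(but-3-en-1-yl)-4-[(tert-butyldimethylsilyl)oxy]-2-[(2S,5S)-2,5-diphenylpyrrolidin-1-yl]-1-methylcyclohex-3-en-1-yl]prop-2-en-1-ol F4 (not isolated), and 1 M HCl releases the auxiliary and returns 7.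

Step 6 (chemoselective oxidation). Oxidation of the hindered, only weakly activated vinyl carbinol by MnO2 may stall, or selectivity over the C3 hydroxyl may be lost under the forcing that it then needs. Fallback, from 11 back to 16, oxidises both carbinols and differentiates the ketones afterwards. Triacetoxyperiodinane (1,1,1-triacetoxy-1,2-benziodoxol-3(1H)-one, CH2Cl2, NaHCO3) gives (3S,4S)-3-(but-3-en-1-yl)-2,2,4-trimethyl-4-(prop-2-enoyl)cyclohexan-1-one F6. Michael addition of 15 under the conditions of step 8 gives 3-{3-[(1S,2S)-2-(but-3-en-1-yl)-1,3,3-trimethyl-4-oxocyclohexyl]-3-oxopropyl}-3-(phenylsulfanyl)oxolan-2-one F7; the α-sulfanyl lactone C–H is far more acidic than the ring ketone, so it should be the donor. NaBH4 (MeOH, −40 °C) should then reduce the cyclohexanone carbonyl faster than the acyclic neopentyl ketone, by axial attack, to the equatorial 3β-alcohol 16.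

**Further compounds**
F1 | step 2 | (3E)-4-[(2S,5S)-2,5-diphenylpyrrolidin-1-yl]but-3-en-2-one | CC(=O)/C=C/N1[C@H](c2ccccc2)CC[C@H]1c1ccccc1
F2 | step 2 | (2S,5S)-1-{(1E)-3-[(tert-butyldimethylsilyl)oxy]buta-1,3-dien-1-yl}-2,5-diphenylpyrrolidine | C=C(O[Si](C)(C)C(C)(C)C)/C=C/N1[C@H](c2ccccc2)CC[C@H]1c1ccccc1
F3 | step 2 | (1R,6S)-6-(but-3-en-1-yl)-4-[(tert-butyldimethylsilyl)oxy]-2-[(2S,5S)-2,5-diphenylpyrrolidin-1-yl]-1-methylcyclohex-3-ene-1-carbaldehyde | C1(O[Si](C)(C)C(C)(C)C)=CC(N2[C@H](c3ccccc3)CC[C@H]2c2ccccc2)[C@@](C=O)(C)[C@@H](CCC=C)C1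
F4 | step 2 | 1-[(1R,6S)-6-(but-3-en-1-yl)-4-[(tert-butyldimethylsilyl)oxy]-2-[(2S,5S)-2,5-diphenylpyrrolidin-1-yl]-1-methylcyclohex-3-en-1-yl]prop-2-en-1-ol | C1(O[Si](C)(C)C(C)(C)C)=CC(N2[C@H](c3ccccc3)CC[C@H]2c2ccccc2)[C@@](C(O)C=C)(C)[C@@H](CCC=C)C1
F5 | step 10 | (1S,3S,4S)-3-(3-iodobutyl)-2,2,4-trimethyl-4-{3-[2-oxo-3-(phenylsulfanyl)oxolan-3-yl]propanoyl}cyclohexyl acetate | CC(=O)O[C@H]1CC[C@@](C(=O)CCC2(Sc3ccccc3)CCOC2=O)(C)[C@@H](CCC(C)I)C1(C)C
F6 | step 6 | (3S,4S)-3-(but-3-en-1-yl)-2,2,4-trimethyl-4-(prop-2-enoyl)cyclohexan-1-one | O=C1CC[C@@](C(=O)C=C)(C)[C@@H](CCC=C)C1(C)C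
F7 | step 6 | 3-{3-[(1S,2S)-2-(but-3-en-1-yl)-1,3,3-trimethyl-4-oxocyclohexyl]-3-oxopropyl}-3-(phenylsulfanyl)oxolan-2-one | O=C1CC[C@@](C(=O)CCC2(Sc3ccccc3)CCOC2=O)(C)[C@@H](CCC=C)C1(C)C
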